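**Plan**

1. Numbering follows the C15 chain, C1≡C2–C3(Br)–C4…C15; the oxolane is O/C4–C7 and the oxocane O/C6–C12, fused at C6–C7. The retrosynthesis cuts C10–Br and C9–O (from a C9=C10 alkene), C3–Br and C13–Br (from alcohols), C9=C10 (ring-closing metathesis), the C6–O bond of the oxocane (reductive etherification of a C6 ketone), and last C6–C7 (5-exo acyl radical cyclisation).
2. Forward, the oxolane is closed first through C6–C7, the C10–C15 piece is then joined through the oxocane oxygen, the eight-membered ring is closed at C9=C10, and the bromides follow (C3 and C13 together, C10 last).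
3. C3/C4 and C12/C13 come from two Sharpless kinetic resolutions of racemic vinyl carbinols (erythro epoxy alcohols). C7 comes from the radical cyclisation (2,5-cis), and C6 from hydride attack on an oxocarbenium ion anti to the C7 arm. C3 and C13 are inverted on bromination, and C9/C10 arise by net syn bromohydroxylation through a transannular oxonium ion.
4. Enabling feature: C6 and C7 are adjacent oxygen-bearing ring-fusion carbons. C7 lies between the oxolane oxygen and C8–C9 (C9 oxygenated), so O–C7=C8–C9(=O) can be an (E)-β-alkoxyacrylate; C6, two atoms from C4, can be an acyl radical whose carbonyl oxygen is later exchanged for the oxocane oxygen.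

Key step: step 7

**Route**

Step 1
Reactants: 1 (triisopropylsilyl)acetylene; 2 acrolein
Product: 4 rac-5-(triisopropylsilyl)pent-1-en-4-yn-3-ol, via lithium (triisopropylsilyl)acetylide 3 (not isolated)
Conditions: n-BuLi, THF, −78 °C; then 2; H2O quench
Reagents that add atoms: none
Why: 1,2-Addition of the lithium acetylide to the aldehyde carbon of acrolein gives the racemic allylic–propargylic alcohol; its stereocentre (C3) is resolved in step 2.

Step 2
Reactants: 4 rac-5-(triisopropylsilyl)pent-1-en-4-yn-3-ol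
Product: 5 (1S)-1-[(2R)-oxiran-2-yl]-3-(triisopropylsilyl)prop-2-yn-1-ol
Conditions: Ti(OiPr)4 (cat.), L-(+)-diisopropyl tartrate, t-BuOOH (0.6 equiv), 4 Å MS, CH2Cl2, −20 °C
Reagents that add atoms: tert-butyl hydroperoxide CC(C)(C)OO
Why: Sharpless kinetic resolution: the L-(+)-tartrate catalyst should epoxidise (R)-4 much faster than (S)-4 and deliver oxygen to the vinyl face anti to the alkynyl group, giving the erythro epoxy alcohol with C3 (S) and C4 (R); unreacted (S)-4 is separated.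

Step 3
Reactants: 5 (1S)-1-[(2R)-oxiran-2-yl]-3-(triisopropylsilyl)prop-2-yn-1-ol
Product: 6 tert-butyldimethyl{[(1S)-1-[(2R)-oxiran-2-yl]-3-(triisopropylsilyl)prop-2-yn-1-yl]oxy}silane
Conditions: TBSCl, imidazole, DMF, 0 °C to rt
Reagents that add atoms: tert-butyldimethylsilyl chloride CC(C)(C)[Si](C)(C)Cl
Why: Standard silylation of the secondary propargylic alcohol; no stereocentre is touched.

Step 4
Reactants: 6 tert-butyldimethyl{[(1S)-1-[(2R)-oxiran-2-yl]-3-(triisopropylsilyl)prop-2-yn-1-yl]oxy}silane; 7 1,3-dithiane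
Product: 9 (2R,3S)-3-[(tert-butyldimethylsilyl)oxy]-1-(1,3-dithian-2-yl)-5-(triisopropylsilyl)pent-4-yn-2-ol, via 2-lithio-1,3-dithiane 8 (not isolated)
Conditions: n-BuLi, THF, −30 °C; then 6, −30 to 0 °C; H2O quench
Reagents that add atoms: none
Why: SN2 opening of the epoxide at its unsubstituted carbon (C5) by the sulfur-stabilised carbanion brings in C6 as a masked aldehyde and frees the C4 hydroxyl with its configuration unchanged.

Step 5
Reactants: 9 (2R,3S)-3-[(tert-butyldimethylsilyl)oxy]-1-(1,3-dithian-2-yl)-5-(triisopropylsilyl)pent-4-yn-2-ol; 10 ethyl propiolate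
Product: 11 ethyl (E)-3-{[(2R,3S)-3-[(tert-butyldimethylsilyl)oxy]-1-(1,3-dithian-2-yl)-5-(triisopropylsilyl)pent-4-yn-2-yl]oxy}prop-2-enoate
Conditions: N-methylmorpholine, CH2Cl2, rt
Reagents that add atoms: none
Why: Amine-catalysed oxa-Michael addition of the C4 hydroxyl to the ynoate should give the (E)-β-alkoxyacrylate, which places C7, C8 and C9 on the C4 oxygen.

Step 6
Reactants: 11 ethyl (E)-3-{[(2R,3S)-3-[(tert-butyldimethylsilyl)oxy]-1-(1,3-dithian-2-yl)-5-(triisopropylsilyl)pent-4-yn-2-yl]oxy}prop-2-enoate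
Product: 12 ethyl (E)-3-{[(3R,4S)-4-[(tert-butyldimethylsilyl)oxy]-1-oxo-6-(triisopropylsilyl)hex-5-yn-3-yl]oxy}prop-2-enoate
Conditions: MeI, CaCO3, MeCN/H2O, 40 °C
Reagents that add atoms: water O
Why: S-Methylation makes the dithiane a leaving group and water hydrolyses it to the C6 aldehyde under buffered conditions that should spare the silyl groups and the β-alkoxyacrylate.

Step 7
Reactants: 12 ethyl (E)-3-{[(3R,4S)-4-[(tert-butyldimethylsilyl)oxy]-1-oxo-6-(triisopropylsilyl)hex-5-yn-3-yl]oxy}prop-2-enoate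
Product: 13 ethyl 2-[(2R,5R)-5-[(1S)-1-[(tert-butyldimethylsilyl)oxy]-3-(triisopropylsilyl)prop-2-yn-1-yl]-3-oxooxolan-2-yl]acetate
Conditions: t-C12H25SH (0.3 equiv), AIBN (portions), PhCl, 80 °C, 0.01 M
Reagents that add atoms: none
Why: The thiyl radical abstracts the aldehydic hydrogen of 12, the nucleophilic C6 acyl radical adds to C7 (the β-carbon of the (E)-β-alkoxyacrylate), and the C8 α-ester radical takes a hydrogen atom from the thiol, which carries the chain. The closest known reactions are acyl radical cyclisations of acyl selenides onto β-alkoxyacrylates, which give cis-2,5-disubstituted oxolan-3-ones, and the thiol-catalysed radical hydroacylation of alkenals. The oxolane (O, C4, C5, C6, C7) closes in the 5-exo-trig mode; no other ring is formed. The one new stereocentre, C7 (R), is controlled by C4: in the chair-like transition state the C4 side chain and the s-trans acrylate both lie pseudo-equatorial, which puts the C7 acetate arm cis to the C4 substituent. The step needs chemoselectivity for the acrylate over 5-exo-dig attack on the C2 alkyne and over decarbonylation; the electron-poor acceptor is polarity-matched to the acyl radical, whereas the alkyne is unactivated and shielded by the triisopropylsilyl group. The C6 carbonyl that results is the handle through which the oxocane oxygen is brought in with cis control in step 12.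

Step 8
Reactants: 14 rac-pent-1-en-3-ol
Product: 15 (1R)-1-[(2S)-oxiran-2-yl]propan-1-ol
Conditions: Ti(OiPr)4 (cat.), D-(−)-diisopropyl tartrate, t-BuOOH (0.6 equiv), 4 Å MS, CH2Cl2, −20 °C
Reagents that add atoms: tert-butyl hydroperoxide CC(C)(C)OO
Why: Sharpless kinetic resolution with the D-(−)-tartrate catalyst should epoxidise (R)-14 fast with oxygen delivery anti to the ethyl group, giving the erythro epoxy alcohol with C12 (S) and C13 (R); (S)-14 remains and is separated.

Step 9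
Reactants: 15 (1R)-1-[(2S)-oxiran-2-yl]propan-1-ol
Product: 16 tert-butyldimethyl{(1R)-1-[(2S)-oxiran-2-yl]propoxy}silane
Conditions: TBSCl, imidazole, DMF, 0 °C to rt
Reagents that add atoms: tert-butyldimethylsilyl chloride CC(C)(C)[Si](C)(C)Cl
Why: Standard silylation of the C13 hydroxyl; no stereocentre is touched.

Step 10
Reactants: 16 tert-butyldimethyl{(1R)-1-[(2S)-oxiran-2-yl]propoxy}silane
Product: 17 (4S,5R)-5-[(tert-butyldimethylsilyl)oxy]hept-1-en-4-ol
Conditions: CH2=CHMgBr, CuI (10 mol%), THF, −40 to −10 °C; H2O quench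
Reagents that add atoms: vinylmagnesium bromide (CH2=CHMgBr) C=C[Mg]Br
Why: Copper-catalysed SN2 opening of the terminal epoxide at its CH2 carbon (C11) by the vinyl Grignard reagent gives the homoallylic alcohol; C12 keeps its configuration.

Step 11
Reactants: 17 (4S,5R)-5-[(tert-butyldimethylsilyl)oxy]hept-1-en-4-ol
Product: 18 (4S,5R)-5-[(tert-butyldimethylsilyl)oxy]-4-[(trimethylsilyl)oxy]hept-1-ene
Conditions: Me3SiCl, Et3N, CH2Cl2, 0 °C
Reagents that add atoms: chlorotrimethylsilane C[Si](C)(C)Cl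
Why: Silylation of the C12 hydroxyl gives the silyl ether that serves as the oxygen nucleophile in the reductive etherification.

Step 12
Reactants: 13 ethyl 2-[(2R,5R)-5-[(1S)-1-[(tert-butyldimethylsilyl)oxy]-3-(triisopropylsilyl)prop-2-yn-1-yl]-3-oxooxolan-2-yl]acetate; 18 (4S,5R)-5-[(tert-butyldimethylsilyl)oxy]-4-[(trimethylsilyl)oxy]hept-1-ene
Product: 20 ethyl 2-[(2R,3R,5R)-3-{[(4S,5R)-5-[(tert-butyldimethylsilyl)oxy]hept-1-en-4-yl]oxy}-5-[(1S)-1-[(tert-butyldimethylsilyl)oxy]-3-(triisopropylsilyl)prop-2-yn-1-yl]oxolan-2-yl]acetate, via oxocarbenium ion 19 (not isolated)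
Conditions: Me3SiOTf (cat.), Et3SiH, CH2Cl2, −78 °C
Reagents that add atoms: none
Why: Reductive etherification: the silyl triflate activates the C6 ketone, the C12 silyl ether oxygen adds, and the oxocarbenium ion should be reduced by Et3SiH on the ring face anti to the C7 acetate arm and the C4 side chain, which sets C6 (R) with the new C6–O bond cis to C7–C8.

Step 13
Reactants: 20 ethyl 2-[(2R,3R,5R)-3-{[(4S,5R)-5-[(tert-butyldimethylsilyl)oxy]hept-1-en-4-yl]oxy}-5-[(1S)-1-[(tert-butyldimethylsilyl)oxy]-3-(triisopropylsilyl)prop-2-yn-1-yl]oxolan-2-yl]acetate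
Product: 21 2-[(2R,3R,5R)-3-{[(4S,5R)-5-[(tert-butyldimethylsilyl)oxy]hept-1-en-4-yl]oxy}-5-[(1S)-1-[(tert-butyldimethylsilyl)oxy]-3-(triisopropylsilyl)prop-2-yn-1-yl]oxolan-2-yl]acetaldehyde
Conditions: i-Bu2AlH (1.1 equiv), CH2Cl2, −78 °C; H2O work-up
Reagents that add atoms: none
Why: Half-reduction of the ethyl ester at low temperature, where the aluminium hemiacetal is stable (helped by chelation to the β-oxygen), should stop at the C9 aldehyde.

Step 14
Reactants: 21 2-[(2R,3R,5R)-3-{[(4S,5R)-5-[(tert-butyldimethylsilyl)oxy]hept-1-en-4-yl]oxy}-5-[(1S)-1-[(tert-butyldimethylsilyl)oxy]-3-(triisopropylsilyl)prop-2-yn-1-yl]oxolan-2-yl]acetaldehyde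
Product: 22 (2R,3R,5R)-2-allyl-3-{[(4S,5R)-5-[(tert-butyldimethylsilyl)oxy]hept-1-en-4-yl]oxy}-5-[(1S)-1-[(tert-butyldimethylsilyl)oxy]-3-(triisopropylsilyl)prop-2-yn-1-yl]oxolane
Conditions: Ph3PCH3Br, KN(SiMe3)2, THF, 0 °C; then 21, −78 to 0 °C
Reagents that add atoms: methyltriphenylphosphonium bromide C[P+](c1ccccc1)(c1ccccc1)c1ccccc1.[Br-]
Why: Wittig methylenation converts the C9 aldehyde into the terminal alkene needed for ring closure.

Step 15
Reactants: 22 (2R,3R,5R)-2-allyl-3-{[(4S,5R)-5-[(tert-butyldimethylsilyl)oxy]hept-1-en-4-yl]oxy}-5-[(1S)-1-[(tert-butyldimethylsilyl)oxy]-3-(triisopropylsilyl)prop-2-yn-1-yl]oxolane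
Product: 23 (2R,3aR,5S,9aR,Z)-5-[(1R)-1-[(tert-butyldimethylsilyl)oxy]propyl]-2-[(1S)-1-[(tert-butyldimethylsilyl)oxy]-3-(triisopropylsilyl)prop-2-yn-1-yl]-3,3a,5,6,9,9a-hexahydro-2H-furo[3,2-b]oxocine
Conditions: second-generation Grubbs catalyst (H2IMes)(PCy3)Cl2Ru=CHPh (5 mol%), CH2Cl2 (2 mM), 40 °C
Reagents that add atoms: none
Why: Ring-closing metathesis of the two allyl groups, held cis on the oxolane (C7–allyl and C6–O–CH(allyl)), should close the oxocene at C9=C10 with loss of ethene; the eight-membered ring can hold only the Z alkene, and the bulky silyl alkyne should not take part.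

Step 16
Reactants: 23 (2R,3aR,5S,9aR,Z)-5-[(1R)-1-[(tert-butyldimethylsilyl)oxy]propyl]-2-[(1S)-1-[(tert-butyldimethylsilyl)oxy]-3-(triisopropylsilyl)prop-2-yn-1-yl]-3,3a,5,6,9,9a-hexahydro-2H-furo[3,2-b]oxocine
Product: 24 (1S)-1-[(2R,3aR,5S,9aR,Z)-5-[(1R)-1-hydroxypropyl]-3,3a,5,6,9,9a-hexahydro-2H-furo[3,2-b]oxocin-2-yl]prop-2-yn-1-ol
Conditions: Bu4NF (excess), THF, 0 °C to rt; H2O work-up
Reagents that add atoms: none
Why: Fluoride cleaves both silyl ethers and the alkynyl C–Si bond in one operation, freeing the C3 and C13 hydroxyls and the terminal alkyne.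

Step 17
Reactants: 24 (1S)-1-[(2R,3aR,5S,9aR,Z)-5-[(1R)-1-hydroxypropyl]-3,3a,5,6,9,9a-hexahydro-2H-furo[3,2-b]oxocin-2-yl]prop-2-yn-1-ol
Product: 25 (2R,3aR,5S,9aR,Z)-5-[(1S)-1-bromopropyl]-2-[(1R)-1-bromoprop-2-yn-1-yl]-3,3a,5,6,9,9a-hexahydro-2H-furo[3,2-b]oxocine
Conditions: CBr4, P(n-C8H17)3, toluene, rt to 70 °C
Reagents that add atoms: carbon tetrabromide BrC(Br)(Br)Br
Why: Appel-type bromination: each alkoxyphosphonium ion is displaced by bromide in an SN2 step, so C3 should go from S to R and C13 from R to S.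

Step 18
Reactants: 25 (2R,3aR,5S,9aR,Z)-5-[(1S)-1-bromopropyl]-2-[(1R)-1-bromoprop-2-yn-1-yl]-3,3a,5,6,9,9a-hexahydro-2H-furo[3,2-b]oxocine
Product: 27 (2R,3aR,5S,7S,8R,9aR)-7-bromo-5-[(1S)-1-bromopropyl]-2-[(1R)-1-bromoprop-2-yn-1-yl]octahydro-2H-furo[3,2-b]oxocin-8-ol (target), via tricyclic oxonium ion 26 (not isolated)
Conditions: N-bromosuccinimide, H2O (10 equiv), MeCN, 0 °C
Reagents that add atoms: N-bromosuccinimide O=C1CCC(=O)N1Br; water O
Why: Bromonium formation at C9=C10, transannular attack of the oxocane oxygen on C9 anti to bromine (five-membered ring; C10 would need a four-membered one) to give the cis-anti-cis tricyclic oxonium ion, and SN2 opening at C9 by water should give net syn addition of Br (C10, S) and OH (C9, R); this is the bromonium-induced transannular oxonium chemistry known for medium-ring Laurencia ethers.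

**Compound list**

1 | (triisopropylsilyl)acetylene | C#C[Si](C(C)C)(C(C)C)C(C)C | starting material
2 | acrolein | C=CC=O | starting material
3 | lithium (triisopropylsilyl)acetylide | [Li]C#C[Si](C(C)C)(C(C)C)C(C)C | intermediate
4 | rac-5-(triisopropylsilyl)pent-1-en-4-yn-3-ol (racemate) | C=CC(O)C#C[Si](C(C)C)(C(C)C)C(C)C | intermediate
5 | (1S)-1-[(2R)-oxiran-2-yl]-3-(triisopropylsilyl)prop-2-yn-1-ol | CC(C)[Si](C(C)C)(C(C)C)C#C[C@H](O)[C@H]1CO1 | intermediate
6 | tert-butyldimethyl{[(1S)-1-[(2R)-oxiran-2-yl]-3-(triisopropylsilyl)prop-2-yn-1-yl]oxy}silane | CC(C)[Si](C(C)C)(C(C)C)C#C[C@H](O[Si](C)(C)C(C)(C)C)[C@H]1CO1 | intermediate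
7 | 1,3-dithiane | C1CSCSC1 | starting material
8 | 2-lithio-1,3-dithiane | [Li]C1SCCCS1 | intermediate
9 | (2R,3S)-3-[(tert-butyldimethylsilyl)oxy]-1-(1,3-dithian-2-yl)-5-(triisopropylsilyl)pent-4-yn-2-ol | CC(C)[Si](C(C)C)(C(C)C)C#C[C@H](O[Si](C)(C)C(C)(C)C)[C@H](O)CC1SCCCS1 | intermediate
10 | ethyl propiolate | C#CC(=O)OCC | starting material
11 | ethyl (E)-3-{[(2R,3S)-3-[(tert-butyldimethylsilyl)oxy]-1-(1,3-dithian-2-yl)-5-(triisopropylsilyl)pent-4-yn-2-yl]oxy}prop-2-enoate | CC(C)[Si](C(C)C)(C(C)C)C#C[C@H](O[Si](C)(C)C(C)(C)C)[C@H](O/C=C/C(=O)OCC)CC1SCCCS1 | intermediate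
12 | ethyl (E)-3-{[(3R,4S)-4-[(tert-butyldimethylsilyl)oxy]-1-oxo-6-(triisopropylsilyl)hex-5-yn-3-yl]oxy}prop-2-enoate | CC(C)[Si](C(C)C)(C(C)C)C#C[C@H](O[Si](C)(C)C(C)(C)C)[C@H](O/C=C/C(=O)OCC)CC=O | intermediate
13 | ethyl 2-[(2R,5R)-5-[(1S)-1-[(tert-butyldimethylsilyl)oxy]-3-(triisopropylsilyl)prop-2-yn-1-yl]-3-oxooxolan-2-yl]acetate | CC(C)[Si](C(C)C)(C(C)C)C#C[C@H](O[Si](C)(C)C(C)(C)C)[C@H]1CC(=O)[C@@H](CC(=O)OCC)O1 | intermediate
14 | rac-pent-1-en-3-ol (racemate) | C=CC(O)CC | starting material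
15 | (1R)-1-[(2S)-oxiran-2-yl]propan-1-ol | CC[C@@H](O)[C@@H]1CO1 | intermediate
16 | tert-butyldimethyl{(1R)-1-[(2S)-oxiran-2-yl]propoxy}silane | CC[C@@H](O[Si](C)(C)C(C)(C)C)[C@@H]1CO1 | intermediate
17 | (4S,5R)-5-[(tert-butyldimethylsilyl)oxy]hept-1-en-4-ol | CC[C@@H](O[Si](C)(C)C(C)(C)C)[C@@H](O)CC=C | intermediate
18 | (4S,5R)-5-[(tert-butyldimethylsilyl)oxy]-4-[(trimethylsilyl)oxy]hept-1-ene | CC[C@@H](O[Si](C)(C)C(C)(C)C)[C@@H](O[Si](C)(C)C)CC=C | intermediate
19 | oxocarbenium ion (C6=O+–C12) from 13 and 18 | CC(C)[Si](C(C)C)(C(C)C)C#C[C@H](O[Si](C)(C)C(C)(C)C)[C@H]1CC(=[O+][C@H]([C@H](O[Si](C)(C)C(C)(C)C)CC)CC=C)[C@@H](CC(=O)OCC)O1 | intermediate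
20 | ethyl 2-[(2R,3R,5R)-3-{[(4S,5R)-5-[(tert-butyldimethylsilyl)oxy]hept-1-en-4-yl]oxy}-5-[(1S)-1-[(tert-butyldimethylsilyl)oxy]-3-(triisopropylsilyl)prop-2-yn-1-yl]oxolan-2-yl]acetate | CC(C)[Si](C(C)C)(C(C)C)C#C[C@H](O[Si](C)(C)C(C)(C)C)[C@H]1C[C@@H](O[C@H]([C@H](O[Si](C)(C)C(C)(C)C)CC)CC=C)[C@@H](CC(=O)OCC)O1 | intermediate
21 | 2-[(2R,3R,5R)-3-{[(4S,5R)-5-[(tert-butyldimethylsilyl)oxy]hept-1-en-4-yl]oxy}-5-[(1S)-1-[(tert-butyldimethylsilyl)oxy]-3-(triisopropylsilyl)prop-2-yn-1-yl]oxolan-2-yl]acetaldehyde | CC(C)[Si](C(C)C)(C(C)C)C#C[C@H](O[Si](C)(C)C(C)(C)C)[C@H]1C[C@@H](O[C@H]([C@H](O[Si](C)(C)C(C)(C)C)CC)CC=C)[C@@H](CC=O)O1 | intermediate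
22 | (2R,3R,5R)-2-allyl-3-{[(4S,5R)-5-[(tert-butyldimethylsilyl)oxy]hept-1-en-4-yl]oxy}-5-[(1S)-1-[(tert-butyldimethylsilyl)oxy]-3-(triisopropylsilyl)prop-2-yn-1-yl]oxolane | CC(C)[Si](C(C)C)(C(C)C)C#C[C@H](O[Si](C)(C)C(C)(C)C)[C@H]1C[C@@H](O[C@H]([C@H](O[Si](C)(C)C(C)(C)C)CC)CC=C)[C@@H](CC=C)O1 | intermediate
23 | (2R,3aR,5S,9aR,Z)-5-[(1R)-1-[(tert-butyldimethylsilyl)oxy]propyl]-2-[(1S)-1-[(tert-butyldimethylsilyl)oxy]-3-(triisopropylsilyl)prop-2-yn-1-yl]-3,3a,5,6,9,9a-hexahydro-2H-furo[3,2-b]oxocine | CC(C)[Si](C(C)C)(C(C)C)C#C[C@H](O[Si](C)(C)C(C)(C)C)[C@H]1C[C@H]2O[C@H]([C@H](O[Si](C)(C)C(C)(C)C)CC)C/C=C\C[C@H]2O1 | intermediate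
24 | (1S)-1-[(2R,3aR,5S,9aR,Z)-5-[(1R)-1-hydroxypropyl]-3,3a,5,6,9,9a-hexahydro-2H-furo[3,2-b]oxocin-2-yl]prop-2-yn-1-ol | C#C[C@H](O)[C@H]1C[C@H]2O[C@H]([C@H](O)CC)C/C=C\C[C@H]2O1 | intermediate
25 | (2R,3aR,5S,9aR,Z)-5-[(1S)-1-bromopropyl]-2-[(1R)-1-bromoprop-2-yn-1-yl]-3,3a,5,6,9,9a-hexahydro-2H-furo[3,2-b]oxocine | C#C[C@@H](Br)[C@H]1C[C@H]2O[C@H]([C@@H](Br)CC)C/C=C\C[C@H]2O1 | intermediate
26 | tricyclic oxonium ion (oxocane oxygen bonded to C6, C9 and C12; bromine on C10) | C#C[C@@H](Br)[C@H]1C[C@H]2[O+]3[C@H]([C@@H](Br)CC)C[C@H](Br)[C@@H]3C[C@H]2O1 | intermediate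
27 | (2R,3aR,5S,7S,8R,9aR)-7-bromo-5-[(1S)-1-bromopropyl]-2-[(1R)-1-bromoprop-2-yn-1-yl]octahydro-2H-furo[3,2-b]oxocin-8-ol | C#C[C@@H](Br)[C@H]1C[C@H]2O[C@H]([C@@H](Br)CC)C[C@H](Br)[C@H](O)C[C@H]2O1 | target

**Summary**

Total step count: 18. Longest linear sequence: 14 (steps 1–7 and 12–18).

Three steps most likely to fail, with fallbacks:

Step 18. The oxonium ion may be opened by water at C12 or C6 (ring contraction to bis-oxolane products) instead of at C9; the oxolane oxygen may compete as the participating group; or water may trap the bromonium ion directly (anti addition). The fallback avoids the oxonium opening and sets out from 25. Epoxidation with dimethyldioxirane (acetone, 0 °C) on the alkene face opposite the C12 side chain should give the 9,10-epoxide F1 (target-chain numbering); this face selectivity would have to be checked. SN2 opening at C10 with bromide (Li2NiBr4, THF, 0 °C) should give the anti bromohydrin F2, which has C10 as in the target but is epimeric at C9. Dess–Martin oxidation should give the α-bromo ketone F3, and hydride reduction on the face anti to the C10 bromine (NaBH4, CeCl3, MeOH, −78 °C) comes back to the route at 27.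

Step 12. The intermolecular reductive etherification joins two hindered secondary partners; direct reduction of the ketone by the silane, or enolisation and β-elimination of the oxolan-3-one, may outrun ether formation. The fallback separates C–O bond formation from the reduction and sets out from 13. Thioketalisation (EtSH, Zn(OTf)2, CH2Cl2) should give the diethyl dithioketal F4. Activation of one sulfur with MeOTf (2,6-di-tert-butyl-4-methylpyridine, 4 Å MS) in the presence of alcohol 17 should give the mixed O,S-ketal F5 (both C6 epimers serve). A second S-methylation in the presence of Et3SiH regenerates oxocarbenium ion 19, which is reduced on the same face as in the main route; the sequence comes back at 20.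

Step 7. The thiol-catalysed chain may be inefficient (slow aldehydic hydrogen abstraction, decarbonylation, thiyl addition to the alkyne); the β-alkoxy aldehyde may lose the vinylogous carbonate by β-elimination at 80 °C; and the 2,5-cis selectivity may erode at that temperature. The fallback forms the same C6–C7 bond by a reductive ketyl–olefin cyclisation at low temperature and sets out from 12. SmI2 (MeOH, THF, −78 °C) should give the hydroxy ester F6 (the C6 configuration is irrelevant because it is removed next). Dess–Martin oxidation of the C6 carbinol comes back to the route at 13.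

Further compounds
F1 | step 18 | 9,10-epoxide of 25 (target-chain numbering; oxygen on the face opposite the C12 side chain) | C#C[C@@H](Br)[C@H]1C[C@H]2O[C@H]([C@@H](Br)CC)C[C@H]3O[C@H]3C[C@H]2O1
F2 | step 18 | anti bromohydrin, C9 epimer of 27 | C#C[C@@H](Br)[C@H]1C[C@H]2O[C@H]([C@@H](Br)CC)C[C@H](Br)[C@@H](O)C[C@H]2O1
F3 | step 18 | α-bromo ketone (C9 ketone corresponding to 27) | C#C[C@@H](Br)[C@H]1C[C@H]2O[C@H]([C@@H](Br)CC)C[C@H](Br)C(=O)C[C@H]2O1
F4 | step 12 | diethyl dithioketal of 13 (3,3-bis(ethylsulfanyl)oxolane) | CC(C)[Si](C(C)C)(C(C)C)C#C[C@H](O[Si](C)(C)C(C)(C)C)[C@H]1CC(SCC)(SCC)[C@@H](CC(=O)OCC)O1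
F5 | step 12 | mixed O,S-ketal of 13 with alcohol 17 (C6 epimers) | CC(C)[Si](C(C)C)(C(C)C)C#C[C@H](O[Si](C)(C)C(C)(C)C)[C@H]1CC(SCC)(O[C@H]([C@H](O[Si](C)(C)C(C)(C)C)CC)CC=C)[C@@H](CC(=O)OCC)O1
F6 | step 7 | ethyl 2-[(2R,3S,5R)-5-[(1S)-1-[(tert-butyldimethylsilyl)oxy]-3-(triisopropylsilyl)prop-2-yn-1-yl]-3-hydroxyoxolan-2-yl]acetate | CC(C)[Si](C(C)C)(C(C)C)C#C[C@H](O[Si](C)(C)C(C)(C)C)[C@H]1C[C@H](O)[C@@H](CC(=O)OCC)O1
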